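# Total synthesis of violacene

**Stereo convention.** Ring atoms are labelled C1–C6 as in the target SMILES: C1 quaternary (Me, chlorovinyl), C2 CH2, C3 (Cl, CH2Br), C4 CHCl, C5 CH2, C6 CHCl. Drawn anticlockwise from C1 and viewed from the top, the target has Me and CH2Br up, and the chlorovinyl group and all three ring Cl down.

**Assumptions (one line).** Dimethyl (S)-2-hydroxyglutarate and (E)-2-chlorovinylboronic acid are treated as commercial (the diester is otherwise one step from L-glutamic acid). The aldol in Step 4 is assumed to close onto the more electrophilic α-silyloxy ketone.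

## Retrosynthesis
1. Violacene comes from anti-BrCl addition across an exocyclic C3=CH2 (trans-diaxial opening, tertiary C–Cl). The C6–Cl comes from SN2 inversion of the C6 alcohol. The C4–Cl comes from α-chlorination of the C3 ketone, trans to the C6–OTBS, and the ketone is then methylenated.
2. The C1 quaternary centre (Me/chlorovinyl) comes from a new Pd(II) 1,4-addition of (E)-ClCH=CH–B(OH)2 to a 4-OTBS-3-methylcyclohexenone, anti to the OTBS.
3. The only ring-forming step is the intramolecular aldol condensation of (S)-5-OTBS-heptane-2,6-dione, which comes from L-2-hydroxyglutarate. That chiral-pool carbon becomes C6 and relays all other stereocentres.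

## Route

**Step 1**
Reactants: 1, dimethyl (2S)-2-hydroxypentanedioate
Product: 2, (2S)-2-hydroxy-N1,N5-dimethoxy-N1,N5-dimethylpentanediamide
Conditions: Me3Al (5 equiv), MeONHMe·HCl (5 equiv), CH2Cl2, 0 °C → rt
Reagents that add atoms: N,O-dimethylhydroxylamine hydrochloride, CNOC.Cl (Me3Al is only a mediator)
Why: Me3Al-mediated Weinreb amidation converts both esters, and removing the enolisable α-ester protects the carbinol stereocentre.

**Step 2**
Reactants: 2
Product: 3, the (2S)-TBS ether of 2
Conditions: TBSCl, imidazole, DMF, rt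
Reagents that add atoms: TBSCl, CC(C)(C)[Si](C)(C)Cl
Why: Standard silylation of the secondary alcohol, with no change at the stereocentre.

**Step 3**
Reactants: 3
Product: 4, (5S)-5-(TBSO)heptane-2,6-dione
Conditions: MeMgBr (2.5 equiv), THF, −78 → 0 °C
Reagents that add atoms: MeMgBr, C[Mg]Br
Why: Weinreb ketone synthesis stops at the ketone because the chelated tetrahedral intermediate is stable, so both ends become methyl ketones.

**Step 4**
Reactants: 4
Product: 5, (4S)-4-(TBSO)-3-methylcyclohex-2-en-1-one
Conditions: pyrrolidine (20 mol %), AcOH (20 mol %), THF, rt → 40 °C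
Reagents that add atoms: none
Why: Enamine-catalysed intramolecular aldol condensation of a 2,6-diketone (Robinson-type) forms the six-membered ring and the β-methyl enone. The γ-stereocentre (C6) is untouched and its configuration is that of the chiral-pool carbon.

**Step 5**
Reactants: 5; 6, (E)-2-chlorovinylboronic acid
Product: 7, (3R,4S)-4-(TBSO)-3-[(E)-2-chloroethenyl]-3-methylcyclohexan-1-one
Conditions: Pd(TFA)2 (10 mol %), 6,6′-dimethyl-2,2′-bipyridine (12 mol %), NH4PF6 (30 mol %), H2O (5 equiv), ClCH2CH2Cl, 60 °C
Reagents that add atoms: 6, (E)-2-chlorovinylboronic acid, OB(O)/C=C/Cl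
Why: Proposed new method: cationic Pd(II) transmetalates to (E)-ClCH=CH–Pd+, which inserts syn into the β,β-disubstituted enone on the face anti to the γ-OTBS and is then protonated by water. The vinyl C–Cl survives because Pd(II) does not insert into it. This sets C1 trans to the C6–O, so chlorovinyl is down, Me is up and OTBS is up. The closest known reaction is Pd/N,N-ligand 1,4-addition of arylboronic acids to β-substituted cyclic enones (quaternary centres), extended here to a chlorine-bearing alkenylboron nucleophile and a γ-stereocentre-controlled substrate.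

**Step 6**
Reactants: 7
Product: 8, (2S,4S,5R)-4-(TBSO)-2-chloro-5-[(E)-2-chloroethenyl]-5-methylcyclohexan-1-one
Conditions: LDA (1.1 equiv), THF, −78 °C; then NCS (1.05 equiv), −78 → −40 °C
Reagents that add atoms: NCS, ClN1C(=O)CCC1=O
Why: Kinetic enolisation at the unhindered C4 (C2 is next to the quaternary centre), then electrophilic chlorination. Axial attack through the chair that keeps OTBS equatorial puts Cl down, trans to the C6–OTBS.

**Step 7**
Reactants: 8
Product: 9, tert-butyl{[(1S,2R,5S)-5-chloro-2-[(E)-2-chloroethenyl]-2-methyl-4-methylidenecyclohexyl]oxy}dimethylsilane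
Conditions: Cp2TiMe2 (3 equiv), toluene, 70 °C, dark
Reagents that add atoms: dimethyltitanocene, C[Ti](C)(C1C=CC=C1)C1C=CC=C1 (supplies the =CH2 carbon)
Why: Petasis methylenation is mild and non-basic, so the α-chloro stereocentre is not epimerised (Zn-based Lombardo conditions would reduce the C–Cl).

**Step 8**
Reactants: 9
Product: 10, (1S,2R,5S)-5-chloro-2-[(E)-2-chloroethenyl]-2-methyl-4-methylidenecyclohexan-1-ol
Conditions: HF·pyridine, pyridine, THF, 0 °C → rt
Reagents that add atoms: none
Why: Buffered fluoride cleaves the hindered TBS ether without the base that could eliminate the allylic chloride.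

**Step 9**
Reactants: 10
Product: 11, (1R,2R,4S)-2,4-dichloro-1-[(E)-2-chloroethenyl]-1-methyl-5-methylidenecyclohexane
Conditions: (i) Tf2O, 2,6-lutidine, CH2Cl2, −78 → −20 °C; (ii) n-Bu4NCl (5 equiv), MeCN/toluene, 0 → 23 °C
Reagents that add atoms: tetrabutylammonium chloride, CCCC[N+](CCCC)(CCCC)CCCC.[Cl-] (the triflate leaves)
Why: SN2 inversion of the axial secondary triflate by chloride (Tf2O/Cl–) takes C6–OH (up) to C6–Cl (down). The triflate is far more reactive than the allylic chloride, so C4 does not epimerise, and the electron-poor chlorovinyl group does not participate.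

**Step 10**
Reactants: 11
Product: 12, violacene, (1R,2S,4R,5R)-1-(bromomethyl)-1,2,4-trichloro-5-[(E)-2-chloroethenyl]-5-methylcyclohexane
Conditions: NBS (1.2 equiv), Et4NCl (3 equiv), CH2Cl2, −20 → 0 °C
Reagents that add atoms: NBS, BrN1C(=O)CCC1=O; tetraethylammonium chloride, CC[N+](CC)(CC)CC.[Cl-]
Why: Bromochlorination is anti-addition across the exocyclic alkene. Br+ adds to the open top face and chloride opens the tertiary bromonium trans-diaxially from below, giving Cl down and CH2Br up, with Markovnikov regiochemistry. The deactivated (E)-chlorovinyl group is not attacked.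

## Compound list
1 | dimethyl (2S)-2-hydroxypentanedioate | COC(=O)[C@@H](O)CCC(=O)OC | starting material
2 | (2S)-2-hydroxy-N1,N5-dimethoxy-N1,N5-dimethylpentanediamide | CON(C)C(=O)[C@@H](O)CCC(=O)N(C)OC | intermediate
3 | (2S)-2-(TBSO)-N1,N5-dimethoxy-N1,N5-dimethylpentanediamide | CON(C)C(=O)[C@@H](O[Si](C)(C)C(C)(C)C)CCC(=O)N(C)OC | intermediate
4 | (5S)-5-(TBSO)heptane-2,6-dione | CC(=O)[C@@H](O[Si](C)(C)C(C)(C)C)CCC(C)=O | intermediate
5 | (4S)-4-(TBSO)-3-methylcyclohex-2-en-1-one | O=C1C=C(C)[C@@H](O[Si](C)(C)C(C)(C)C)CC1 | intermediate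
6 | (E)-(2-chloroethenyl)boronic acid | OB(O)/C=C/Cl | starting material
7 | (3R,4S)-4-(TBSO)-3-[(E)-2-chloroethenyl]-3-methylcyclohexan-1-one | C[C@]1(/C=C/Cl)CC(=O)CC[C@@H]1O[Si](C)(C)C(C)(C)C | intermediate
8 | (2S,4S,5R)-4-(TBSO)-2-chloro-5-[(E)-2-chloroethenyl]-5-methylcyclohexan-1-one | C[C@]1(/C=C/Cl)CC(=O)[C@@H](Cl)C[C@@H]1O[Si](C)(C)C(C)(C)C | intermediate
9 | TBS ether of 10 (name in Step 7) | C[C@]1(/C=C/Cl)CC(=C)[C@@H](Cl)C[C@@H]1O[Si](C)(C)C(C)(C)C | intermediate
10 | (1S,2R,5S)-5-chloro-2-[(E)-2-chloroethenyl]-2-methyl-4-methylidenecyclohexan-1-ol | C[C@]1(/C=C/Cl)CC(=C)[C@@H](Cl)C[C@@H]1O | intermediate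
11 | (1R,2R,4S)-2,4-dichloro-1-[(E)-2-chloroethenyl]-1-methyl-5-methylidenecyclohexane | C[C@]1(/C=C/Cl)CC(=C)[C@@H](Cl)C[C@H]1Cl | intermediate
12 | violacene, (1R,2S,4R,5R)-1-(bromomethyl)-1,2,4-trichloro-5-[(E)-2-chloroethenyl]-5-methylcyclohexane | C[C@]1(/C=C/Cl)C[C@](Cl)(CBr)[C@@H](Cl)C[C@H]1Cl | target

**Total steps:** 10. **Longest linear sequence:** 10 (compound 1 → 12); the boronic acid 6 enters at Step 5.

## Three steps most likely to fail
1. **Step 5 (proposed new Pd(II) chlorovinylation).** Risks are protodeboronation, loss of the vinyl C–Cl, and poor conversion on a β,β-disubstituted enone. Fallback (known chemistry): Cu-catalysed conjugate addition of vinylMgBr (CuBr·SMe2, TMSCl) to 5, trans to OTBS. Then ozonolysis to the quaternary aldehyde and Takai–Utimoto CHCl3/CrCl2 olefination to the (E)-chlorovinyl group, separating any Z isomer.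
2. **Step 9 (neopentylic SN2 at C6).** Risks are E2 elimination toward C5 and retention through ion pairing. Fallback: at ketone stage 8, remove the TBS group, dehydrate (Burgess) to the C5=C6 alkene, and install C6–Cl by Co-catalysed MHAT hydrochlorination (Co(salen), PhSiH3, TsCl) with chromatographic separation of diastereomers. Then resume with Petasis methylenation and the final bromochlorination.
3. **Step 10 (diastereoselective bromochlorination forming the tertiary chloride).** Risks are modest dr, because the axial chloride attack is syn to the axial chlorovinyl group, and dibromide formation. Fallback: epoxidise the C3=CH2 of 11 with mCPBA from the open top face, and open with a Lewis-acidic chloride source (TiCl4) at the tertiary carbon with inversion to give Cl down and CH2OH up. Then convert CH2OH to CH2Br by Appel (PPh3/CBr4).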